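## The problem

Target 34 is a labdane-type acid. Ring A is C1–C5/C10 and ring B is C5–C10; C4 carries the C18 methyl and the C19 carboxyl, C10 the C20 methyl, C8 an exocyclic methylene (C17), and C9 a chain C11–C15 (methyl C16 on C13) ending in an (E)-caffeate. With the face of C20 called β, H5, H9 and the C19 carboxyl are also β. The decalin is therefore cis-fused, and the C9 chain is α, on the concave side and cis to C1. C4 and C10 are quaternary and flank C5; these three contiguous centres are the hard core. C9 can be controlled by the finished bicycle, but only for a reagent that enters from the convex β face, so the hydrogen at C9, not the chain, is what substrate control can deliver. C13 (S) is too remote for ring control and must be bought. The 1,1-disubstituted C8=C17 alkene, the base-labile caffeate, its oxidisable catechol and the neopentyl C19 acid (not releasable from a simple alkyl ester beside the caffeate) forbid harsh late steps. The enabling feature is that C10 bears a methyl and sits between C5 and C9: before ring A exists, ring B can be a 4-methylcyclohexa-2,5-dien-1-one (carbonyl at C7) whose arms C5=C6 and C9=C8 are enantiotopic. Closing ring A by attack of C4 on C5 then fixes C4, C5 and C10 together and leaves the C8=C9–C7=O enone for C9 and C17.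

## Retrosynthesis

**Caffeate and protecting groups (34 ⇒ 33 ⇒ 29 + 32).** The C15–O acyl bond is cut last, because the acrylate and catechol would not survive the hydride, organometallic and palladium hydride steps before it. Acid 32 carries the phenols as silyl ethers and alcohol 29 carries C19 as a 2-(trimethylsilyl)ethyl ester. One fluoride treatment of 33 then frees three groups by attack at silicon, without acyl attack at the neopentyl ester, acid or hydrogenation.

**Exocyclic methylene (29 ⇒ 28 ⇒ 27 ⇒ 26 ⇒ 25).** The key step leaves oxygen at C7, not C8, so a C8 ketone olefination is not available. The C7 carbonyl is used to bring in C17 and is then removed with retention of the exocyclic alkene. Cutting C7–H leads to allylic formate 27, from alcohol 26 and α-methylene ketone 25. The forward reaction must deliver hydride to the ring terminus of the C7–C8–C17 allyl unit, which palladium-catalysed formate hydrogenolysis does.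

**C17 and H9 (25 ⇒ 23 ⇒ 21).** Cutting C8–C17 and C9–H leads to enone 21, which already carries the chain on C9. Conjugate hydride addition gives the C7–C8 enolate regiospecifically for a Mannich reaction and puts H9 on the convex β face, which places the chain α. The neighbouring option, adding the chain as a cuprate to the unsubstituted enone, would put the carbon nucleophile on the β face and give the C9 epimer. This order costs one oxidation but uses the facial bias instead of fighting it.

**C9–C11 (21 ⇒ 13 + 18).** Conjugate addition of Grignard reagent 19 (from bromide 18) to enone 13 gives silyl enol ether 20, and dehydrogenation restores the enone. The C9 configuration formed in the addition is irrelevant.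

**C19 oxidation level (13 ⇒ 12 ⇒ 11).** Aldehyde to acid to fluoride-labile ester, before any organometallic step.

**Ring A (11 ⇒ 10).** The C4–C5 bond is cut. Precursor 10 is a racemic aldehyde on a symmetric dienone with no fixed stereocentre. The forward reaction must choose one enone arm and one enamine face.

**Ring B (10 ⇒ 9 ⇒ 8 ⇒ 5 + 6).** The dienone comes from cyclohexenone 8 by dehydrogenation. Enone 8 comes from Robinson annulation of α-branched aldehyde 5 with methyl vinyl ketone 6, which makes the quaternary carbon (future C10). The second aldehyde stays masked as its dimethyl acetal 9 until no base or amine is left.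

**Nine-carbon chain (5 ⇒ 4 ⇒ 2 ⇒ 1).** Melonal 1 already has all nine carbons. Acetalisation, allylic oxidation of the (E)-methyl group to enal 4 (through alcohol 3) and hydrogenation give 5. Both methyl-bearing centres are later erased, so racemic material suffices.

**Side chain and acyl donor (18 ⇒ 17 ⇒ 16 ⇒ 15 ⇒ 14; 32 ⇒ 31 ⇒ 30).** C13 is bought as methyl hydrogen (R)-3-methylglutarate 14. Its acid end becomes C15 and its ester end C11. Caffeic acid 30 is silylated to 32.

## Roads not taken

**Alternative 1:** Cut C3–C4 and C5–C10. An Et2AlCl-promoted intramolecular Diels–Alder reaction of a (Z)-diene (C10=C1–C2=C3) with an (E)-2-methyl enoate (C4=C5), tethered through C6–C9, would give octalin A1.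
- Merits: two bonds, both quaternary carbons and C5 form in one concerted step. The C4 configuration follows from the enoate geometry. C8 has oxygen on the right carbon, so C17 comes from ketone olefination in two steps, and C9 with its chain is present from the start. In late-stage economy at C8/C9 this road is better than the chosen one.
- Weak points: the diene terminus C10 is fully substituted and Z, so the s-cis conformer is strained and 1,5-hydrogen shift competes. A trisubstituted dienophile must form the second quaternary carbon in the same step. C8, C9 and C13 must first be set in an open chain and then relay their configuration to C5/C10 through the tether; cis fusion is not assured. C1=C2 must be hydrogenated afterwards, and the methyl ester of A1 cannot be cleaved beside a caffeate.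
- Against it the chosen plan sets a catalytic key step that creates absolute configuration from a racemic nine-carbon aldehyde with no stereochemical load in the precursor.

**Alternative 2:** Cut C10–C20 and C9–C11. LiCu(CH3)2 would add methyl to C10 of octalone A3, and the C8 enolate would be alkylated at C9 by iodide A4 to give ketone A2.
- Merits: conjugate methylation of such octalones reliably gives the cis-fused angular-methyl decalone, which is the fusion needed. The C8 ketone is ready for olefination. C9 is α to the ketone and can be corrected by equilibration. In all three respects this road is better than the chosen one, which spends five steps moving functionality from C7 to C8 and sets C9 kinetically.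
- Weak points: alkylation of a hindered cuprate-derived enolate next to a new quaternary carbon with an unactivated primary iodide is slow and prone to proton transfer. A2 has no C18, so the second quaternary carbon must be made later by methylating a C19 carbonyl derivative on the concave α face of ring A. A3 must first be made enantiopure with C4 and C5 set.
- Against it the chosen plan sets both quaternary carbons and C5 in one step.

**Alternative 3:** Cut C4–C5 and C1–C10. Diels–Alder reaction of the acetonide of (1R,2S)-3-methylcyclohexa-3,5-diene-1,2-diol A6 with citraconic anhydride A7 would give the endo bicyclo[2.2.2]octene A5; glycol cleavage would later open ring A.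
- Merits: absolute configuration comes from an enantiopure diene. The cyclic dienophile guarantees the cis H5/C20 relation. Both quaternary carbons form, with the acetonide controlling the face. In certainty of configuration at C4, C5 and C10 this road is better than the chosen one, which rests on untested catalyst control.
- Weak points: the orientation of the two methyl-bearing termini and dimerisation of A6 are open. After glycol cleavage C1 carries a surplus formyl carbon that must be excised, and C2=C3 must be reduced. All of ring B (C7, C8, C17 and the C9 chain with its stereocentre) must be built from the two anhydride carbonyls, which first have to be told apart.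
- Against it the chosen plan offers a key-step product that already contains ring B as an enone, and a much shorter route.

Key step: step 7

Assumption: the (1R,2R) catalyst is written for step 7; its sense of induction for this substrate cannot be derived with confidence, and the (1S,2S) antipode is used unchanged in its place if the other enone arm is selected.

Step 1
Reactants: 1 2,6-dimethylhept-5-enal (melonal, racemic)
Product: 2 7,7-dimethoxy-2,6-dimethylhept-2-ene
Conditions: HC(OMe)3, MeOH, p-TsOH (1 mol %), rt; Et3N
Reagents that add atoms: trimethyl orthoformate, COC(OC)OC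
Why: Acid-catalysed acetalisation with an orthoformate as water scavenger masks the carbon that becomes C19; the stereocentre stays racemic, which is harmless because step 7 erases it.

Step 2
Reactants: 2 7,7-dimethoxy-2,6-dimethylhept-2-ene
Product: 4 (E)-7,7-dimethoxy-2,6-dimethylhept-2-enal, via allylic alcohol 3 (not isolated)
Conditions: SeO2 (10 mol %), t-BuOOH, CH2Cl2, rt; crude, MnO2, CH2Cl2, rt
Reagents that add atoms: selenium dioxide, O=[Se]=O; tert-butyl hydroperoxide, CC(C)(C)OO
Why: Riley allylic oxidation (ene reaction, then [2,3]-shift) of a trisubstituted alkene attacks the (E)-methyl group selectively; MnO2 takes the allylic alcohol in the crude mixture on to the enal.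

Step 3
Reactants: 4 (E)-7,7-dimethoxy-2,6-dimethylhept-2-enal
Product: 5 7,7-dimethoxy-2,6-dimethylheptanal (mixture of stereoisomers)
Conditions: H2 (1 atm), 10 % Pd/C, EtOAc, rt
Reagents that add atoms: none
Why: Heterogeneous hydrogenation reduces the conjugated C=C of an enal well before the aldehyde; the new centre is uncontrolled and irrelevant, since it becomes the symmetric quaternary carbon of the dienone.

Step 4
Reactants: 5 7,7-dimethoxy-2,6-dimethylheptanal; 6 but-3-en-2-one (methyl vinyl ketone)
Product: 8 4-(5,5-dimethoxy-4-methylpentyl)-4-methylcyclohex-2-en-1-one, via keto aldehyde 7 (not isolated)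
Conditions: KOH (0.2 equiv), MeOH, 0 °C, then 60 °C
Reagents that add atoms: none
Why: Robinson annulation of an α-branched aldehyde: Michael addition gives 7, whose methyl ketone condenses with the now non-enolisable aldehyde to the 4,4-disubstituted cyclohexenone; base leaves the acetal intact.

Step 5
Reactants: 8 4-(5,5-dimethoxy-4-methylpentyl)-4-methylcyclohex-2-en-1-one
Product: 9 4-(5,5-dimethoxy-4-methylpentyl)-4-methylcyclohexa-2,5-dien-1-one
Conditions: DDQ (1.5 equiv), 1,4-dioxane, reflux
Reagents that add atoms: none
Why: Quinone dehydrogenation of a 4,4-disubstituted cyclohexenone is the standard entry to cross-conjugated dienones, and the quaternary carbon blocks aromatisation; the ring carbon is no longer stereogenic.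

Step 6
Reactants: 9 4-(5,5-dimethoxy-4-methylpentyl)-4-methylcyclohexa-2,5-dien-1-one
Product: 10 2-methyl-5-(1-methyl-4-oxocyclohexa-2,5-dien-1-yl)pentanal (racemic)
Conditions: 1 M aq. HCl, THF, 0 °C to rt
Reagents that add atoms: water, O
Why: Mild aqueous acid hydrolyses the dimethyl acetal; with no amine or base present the free aldehyde does not yet add to the dienone.

Step 7
Reactants: 10 2-methyl-5-(1-methyl-4-oxocyclohexa-2,5-dien-1-yl)pentanal
Product: 11 (1S,4aR,8aS)-1,4a-dimethyl-7-oxo-1,2,3,4,4a,7,8,8a-octahydronaphthalene-1-carbaldehyde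
Conditions: 1-[(1R,2R)-2-aminocyclohexyl]-3-[3,5-bis(trifluoromethyl)phenyl]thiourea (20 mol %), PhCO2H (20 mol %), H2O (2 equiv), toluene, rt
Reagents that add atoms: none
Why: Proposed new method: the primary amine condenses with 10 to an (E)-enamine, which erases the aldehyde α-centre so that both enantiomers of 10 converge, and the enamine carbon C4 adds to C5 of the dienone (activated by hydrogen bonding of the thiourea to the C7 carbonyl) in an intramolecular Michael reaction; hydrolysis of the product imine releases 11 and the catalyst. The closest known reaction types are the secondary-amine-catalysed desymmetrising intramolecular Michael addition of α-unbranched aldehydes to 4,4-disubstituted cyclohexadienones and the primary-amine–thiourea-catalysed intermolecular Michael addition of α,α-disubstituted aldehydes that builds quaternary carbons; their combination in one substrate is the untested element. Ring A closes in a 6-exo-trig mode through a chair-like transition state. Because the three-carbon tether is anchored on C10, C4 can reach C5 only on the face that carries C1, so C4–C5 forms syn to C1–C10, the fusion is necessarily cis, and C5 and C10 arise as a pair. Which enantiotopic arm (C5=C6 or C9=C8) is attacked, and with it the absolute configuration of C5 and C10, is decided by the chiral catalyst. C4 is decided by the enamine geometry together with the orientation of the enamine plane in the chair, which must place the formyl carbon anti to C6. The step therefore needs arm selectivity, which rests on the rigid planar dienone held by the thiourea, and C4 diastereoselectivity, which rests on the E preference of the enamine (methyl against chain) and is the less secure of the two.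

Step 8
Reactants: 11 (1S,4aR,8aS)-1,4a-dimethyl-7-oxo-1,2,3,4,4a,7,8,8a-octahydronaphthalene-1-carbaldehyde
Product: 12 (1S,4aR,8aS)-1,4a-dimethyl-7-oxo-1,2,3,4,4a,7,8,8a-octahydronaphthalene-1-carboxylic acid
Conditions: NaClO2, NaH2PO4, 2-methylbut-2-ene, t-BuOH/H2O, 0 °C to rt
Reagents that add atoms: sodium chlorite, [Na+].[O-]Cl=O
Why: Pinnick oxidation converts even neopentyl aldehydes to acids; the alkene scavenger protects the enone from hypochlorite, and the quaternary C4 cannot epimerise.

Step 9
Reactants: 12 (1S,4aR,8aS)-1,4a-dimethyl-7-oxo-1,2,3,4,4a,7,8,8a-octahydronaphthalene-1-carboxylic acid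
Product: 13 2-(trimethylsilyl)ethyl (1S,4aR,8aS)-1,4a-dimethyl-7-oxo-1,2,3,4,4a,7,8,8a-octahydronaphthalene-1-carboxylate
Conditions: Me3SiCH2CH2OH, PPh3, DIAD, THF, 0 °C to rt
Reagents that add atoms: 2-(trimethylsilyl)ethanol, C[Si](C)(C)CCO
Why: Mitsunobu esterification activates the primary alcohol, so the hindered carboxylate reacts as an oxygen nucleophile away from its neopentyl centre; the ester is later cleaved at silicon, again independent of the hindrance.

Step 10
Reactants: 14 (3R)-5-methoxy-3-methyl-5-oxopentanoic acid (methyl hydrogen (R)-3-methylglutarate)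
Product: 15 methyl (3R)-5-hydroxy-3-methylpentanoate
Conditions: BH3·SMe2, THF, 0 °C to rt; MeOH
Reagents that add atoms: none
Why: Borane reduces a carboxylic acid chemoselectively beside a methyl ester; the acid carbon becomes C15 and the C13 stereocentre is not involved.

Step 11
Reactants: 15 methyl (3R)-5-hydroxy-3-methylpentanoate
Product: 16 methyl (3R)-5-{[tert-butyl(dimethyl)silyl]oxy}-3-methylpentanoate
Conditions: t-BuMe2SiCl, imidazole, DMF, rt
Reagents that add atoms: tert-butyldimethylsilyl chloride, CC(C)(C)[Si](C)(C)Cl
Why: Standard silylation of a primary alcohol; it also prevents lactonisation of the hydroxy ester.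

Step 12
Reactants: 16 methyl (3R)-5-{[tert-butyl(dimethyl)silyl]oxy}-3-methylpentanoate
Product: 17 (3S)-5-{[tert-butyl(dimethyl)silyl]oxy}-3-methylpentan-1-ol
Conditions: LiAlH4, Et2O, 0 °C
Reagents that add atoms: none
Why: Hydride reduction of the ester gives the primary alcohol that becomes C11; the silyl ether is stable and the descriptor changes only through ligand priorities.

Step 13
Reactants: 17 (3S)-5-{[tert-butyl(dimethyl)silyl]oxy}-3-methylpentan-1-ol
Product: 18 {[(3R)-5-bromo-3-methylpentyl]oxy}(tert-butyl)dimethylsilane
Conditions: CBr4, PPh3, CH2Cl2, 0 °C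
Reagents that add atoms: carbon tetrabromide, BrC(Br)(Br)Br
Why: Appel bromination proceeds by SN2 at the primary carbon under neutral conditions that keep the silyl ether.

Step 14
Reactants: 18 {[(3R)-5-bromo-3-methylpentyl]oxy}(tert-butyl)dimethylsilane; 13 2-(trimethylsilyl)ethyl (1S,4aR,8aS)-1,4a-dimethyl-7-oxo-1,2,3,4,4a,7,8,8a-octahydronaphthalene-1-carboxylate
Product: 21 2-(trimethylsilyl)ethyl ester of the C8=C9 enone bearing the (3S)-5-(tert-butyldimethylsilyloxy)-3-methylpentyl chain on C9 (C7 ketone; H5/C19 ester/C20 all β), via Grignard reagent 19 (not isolated), via silyl enol ether 20 (not isolated)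
Conditions: 18, Mg, THF, rt; then 13, CuBr·SMe2 (20 mol %), Me3SiCl, THF, −78 °C; crude, Pd(OAc)2 (1.1 equiv), MeCN, rt
Reagents that add atoms: none
Why: Copper-catalysed, Me3SiCl-accelerated conjugate addition of the Grignard reagent gives silyl enol ether 20, and Saegusa–Ito oxidation (palladation at C8, syn β-hydride elimination of H9) restores the enone with the chain on C9. The C9 configuration made in the addition is deliberately erased, because a carbon nucleophile enters from the convex β face and would put the chain on the wrong side.

Step 15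
Reactants: 21 enone ester with the chain on C9
Product: 23 C7 ketone with H9 β and chain α and a dimethylaminomethyl group on C8 (C8 unassigned), via silyl enol ether 22 (not isolated)
Conditions: [(Ph3P)CuH]6 (5 mol %), PhMe2SiH, toluene, rt; then Me2N=CH2 I, CH2Cl2, rt; aq. NaHCO3
Reagents that add atoms: N,N-dimethylmethyleneiminium iodide (Eschenmoser's salt), C=[N+](C)C.[I-]
Why: Copper hydride 1,4-hydrosilylation delivers hydride to C9 from the convex β face, because the α face is shielded in either half-chair of ring B (by axial C1, or by C4 with its α-methyl lying under the ring); this sets H9 β and the chain α. The C7–C8 silyl enol ether forms regiospecifically, and its Mannich reaction with the iminium salt attaches C17 to C8.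

Step 16
Reactants: 23 Mannich base
Product: 25 α-methylene ketone (C7=O; C8=C17; H9 β and chain α), via ammonium iodide 24 (not isolated)
Conditions: MeI, Et2O, rt; then aq. NaHCO3, CH2Cl2, rt
Reagents that add atoms: none
Why: Quaternisation and E1cB loss of trimethylamine is the classical route from Mannich bases to α-methylene ketones; the weak base avoids migration of the alkene to C8=C9, which would erase C9.

Step 17
Reactants: 25 α-methylene ketone
Product: 26 allylic alcohol (C7–OH, configuration unassigned; C8=C17)
Conditions: NaBH4, CeCl3·7H2O, MeOH, −40 °C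
Reagents that add atoms: none
Why: Luche conditions give clean 1,2-reduction of the enone; the C7 configuration is immaterial because C7 becomes a methylene in step 19.

Step 18
Reactants: 26 allylic alcohol
Product: 27 allylic formate (C7–OCHO; C8=C17)
Conditions: HCO2H, Ac2O, pyridine, 0 °C to rt
Reagents that add atoms: formic acid, O=CO (delivered as acetic formic anhydride, CC(=O)OC=O)
Why: Acetic formic anhydride formylates secondary alcohols selectively at the formyl carbon under buffered conditions that keep the silyl ether and the allylic system.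

Step 19
Reactants: 27 allylic formate
Product: 28 2-(trimethylsilyl)ethyl (1S,4aR,5R,8aS)-5-[(3S)-5-{[tert-butyl(dimethyl)silyl]oxy}-3-methylpentyl]-1,4a-dimethyl-6-methylidenedecahydronaphthalene-1-carboxylate
Conditions: Pd(OAc)2 (5 mol %), PBu3 (5 mol %), THF, rt to 50 °C
Reagents that add atoms: none
Why: Palladium-catalysed formate hydrogenolysis (Tsuji–Trost-type reduction): ionisation gives the C7–C8–C17 π-allylpalladium formate, CO2 is lost, and hydride passes from palladium to the more substituted terminus C7, which leaves the exocyclic C8=C17 alkene; C9 is not touched.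

Step 20
Reactants: 28 silyl ether
Product: 29 2-(trimethylsilyl)ethyl (1S,4aR,5R,8aS)-5-[(3S)-5-hydroxy-3-methylpentyl]-1,4a-dimethyl-6-methylidenedecahydronaphthalene-1-carboxylate
Conditions: camphorsulfonic acid (10 mol %), MeOH/CH2Cl2, 0 °C
Reagents that add atoms: none
Why: Acid-catalysed methanolysis removes the primary silyl ether; the 2-(trimethylsilyl)ethyl ester and the 1,1-disubstituted alkene tolerate brief mild acid.

Step 21
Reactants: 30 (E)-3-(3,4-dihydroxyphenyl)prop-2-enoic acid (caffeic acid)
Product: 32 (E)-3-[3,4-bis({[tert-butyl(dimethyl)silyl]oxy})phenyl]prop-2-enoic acid, via silyl ester 31 (not isolated)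
Conditions: t-BuMe2SiCl (3.5 equiv), imidazole, DMF, rt; then K2CO3 (cat.), MeOH/THF/H2O, 0 °C; citric acid
Reagents that add atoms: tert-butyldimethylsilyl chloride, CC(C)(C)[Si](C)(C)Cl
Why: Exhaustive silylation followed by selective hydrolysis of the labile silyl ester leaves the two aryl silyl ethers and the E alkene.

Step 22
Reactants: 29 primary alcohol; 32 (E)-3-[3,4-bis({[tert-butyl(dimethyl)silyl]oxy})phenyl]prop-2-enoic acid
Product: 33 2-(trimethylsilyl)ethyl (1S,4aR,5R,8aS)-5-[(3S)-5-({(2E)-3-[3,4-bis({[tert-butyl(dimethyl)silyl]oxy})phenyl]prop-2-enoyl}oxy)-3-methylpentyl]-1,4a-dimethyl-6-methylidenedecahydronaphthalene-1-carboxylate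
Conditions: DCC, DMAP (10 mol %), CH2Cl2, 0 °C to rt
Reagents that add atoms: none
Why: Steglich esterification of an unhindered primary alcohol with a cinnamic acid proceeds under neutral conditions and keeps the alkene geometry.

Step 23
Reactants: 33 fully protected ester
Product: 34 (1S,4aR,5R,8aS)-5-[(3S)-5-{[(2E)-3-(3,4-dihydroxyphenyl)prop-2-enoyl]oxy}-3-methylpentyl]-1,4a-dimethyl-6-methylidenedecahydronaphthalene-1-carboxylic acid
Conditions: Bu4NF (5 equiv), AcOH (2 equiv), THF, 0 °C to rt, under Ar
Reagents that add atoms: none
Why: Fluoride cleaves both aryl silyl ethers and fragments the 2-(trimethylsilyl)ethyl ester (attack at silicon, loss of ethene) in one operation, without strong acid, strong base or reduction, so the exocyclic alkene and the caffeate should survive.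

## Compound list

1 | 2,6-dimethylhept-5-enal (melonal), racemic | CC(C)=CCCC(C)C=O | starting material
2 | 7,7-dimethoxy-2,6-dimethylhept-2-ene, racemic | COC(OC)C(C)CCC=C(C)C | intermediate
3 | (E)-7,7-dimethoxy-2,6-dimethylhept-2-en-1-ol, racemic | COC(OC)C(C)CC/C=C(\C)CO | intermediate (not isolated)
4 | (E)-7,7-dimethoxy-2,6-dimethylhept-2-enal, racemic | COC(OC)C(C)CC/C=C(\C)C=O | intermediate
5 | 7,7-dimethoxy-2,6-dimethylheptanal, mixture of stereoisomers | COC(OC)C(C)CCCC(C)C=O | intermediate
6 | but-3-en-2-one (methyl vinyl ketone) | CC(=O)C=C | starting material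
7 | 2-(5,5-dimethoxy-4-methylpentyl)-2-methyl-5-oxohexanal, mixture of stereoisomers | COC(OC)C(C)CCCC(C)(C=O)CCC(C)=O | intermediate (not isolated)
8 | 4-(5,5-dimethoxy-4-methylpentyl)-4-methylcyclohex-2-en-1-one, mixture of stereoisomers | COC(OC)C(C)CCCC1(C)CCC(=O)C=C1 | intermediate
9 | 4-(5,5-dimethoxy-4-methylpentyl)-4-methylcyclohexa-2,5-dien-1-one, racemic | COC(OC)C(C)CCCC1(C)C=CC(=O)C=C1 | intermediate
10 | 2-methyl-5-(1-methyl-4-oxocyclohexa-2,5-dien-1-yl)pentanal, racemic | O=CC(C)CCCC1(C)C=CC(=O)C=C1 | intermediate
11 | (1S,4aR,8aS)-1,4a-dimethyl-7-oxo-1,2,3,4,4a,7,8,8a-octahydronaphthalene-1-carbaldehyde (cis-fused) | O=C1C[C@H]2[C@](C)(CCC[C@]2(C)C=O)C=C1 | intermediate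
12 | (1S,4aR,8aS)-1,4a-dimethyl-7-oxo-1,2,3,4,4a,7,8,8a-octahydronaphthalene-1-carboxylic acid | O=C1C[C@H]2[C@](C)(CCC[C@]2(C)C(=O)O)C=C1 | intermediate
13 | 2-(trimethylsilyl)ethyl (1S,4aR,8aS)-1,4a-dimethyl-7-oxo-1,2,3,4,4a,7,8,8a-octahydronaphthalene-1-carboxylate | O=C1C[C@H]2[C@](C)(CCC[C@]2(C)C(=O)OCC[Si](C)(C)C)C=C1 | intermediate
14 | (3R)-5-methoxy-3-methyl-5-oxopentanoic acid (methyl hydrogen (R)-3-methylglutarate) | COC(=O)C[C@H](C)CC(=O)O | starting material
15 | methyl (3R)-5-hydroxy-3-methylpentanoate | COC(=O)C[C@H](C)CCO | intermediate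
16 | methyl (3R)-5-{[tert-butyl(dimethyl)silyl]oxy}-3-methylpentanoate | COC(=O)C[C@H](C)CCO[Si](C)(C)C(C)(C)C | intermediate
17 | (3S)-5-{[tert-butyl(dimethyl)silyl]oxy}-3-methylpentan-1-ol | OCC[C@H](C)CCO[Si](C)(C)C(C)(C)C | intermediate
18 | {[(3R)-5-bromo-3-methylpentyl]oxy}(tert-butyl)dimethylsilane | BrCC[C@H](C)CCO[Si](C)(C)C(C)(C)C | intermediate
19 | [(3R)-5-{[tert-butyl(dimethyl)silyl]oxy}-3-methylpentyl]magnesium bromide | Br[Mg]CC[C@H](C)CCO[Si](C)(C)C(C)(C)C | intermediate (not isolated)
20 | C7 trimethylsilyl enol ether (C7=C8) of the 1,4-adduct of 19 to 13; chain on C9, either C9 epimer; H5, C19 ester and C20 β; 13S | C[Si](C)(C)OC=1C[C@H]2[C@](C)(CCC[C@]2(C)C(=O)OCC[Si](C)(C)C)C(CC[C@H](C)CCO[Si](C)(C)C(C)(C)C)C=1 | intermediate (not isolated)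
21 | 2-(trimethylsilyl)ethyl ester of the cis-fused C8=C9 enone (C7 ketone) bearing on C9 the (3S)-5-(tert-butyldimethylsilyloxy)-3-methylpentyl chain; H5, C19 ester and C20 β | O=C1C[C@H]2[C@](C)(CCC[C@]2(C)C(=O)OCC[Si](C)(C)C)C(CC[C@H](C)CCO[Si](C)(C)C(C)(C)C)=C1 | intermediate
22 | C7 dimethyl(phenyl)silyl enol ether (C7=C8) from 21; H9 β, chain α | C[Si](C)(c3ccccc3)OC=1C[C@H]2[C@](C)(CCC[C@]2(C)C(=O)OCC[Si](C)(C)C)[C@H](CC[C@H](C)CCO[Si](C)(C)C(C)(C)C)C=1 | intermediate (not isolated)
23 | Mannich base: C7 ketone with 8-(dimethylaminomethyl) (C8 unassigned), H9 β, chain α; otherwise as 21 | O=C1C[C@H]2[C@](C)(CCC[C@]2(C)C(=O)OCC[Si](C)(C)C)[C@H](CC[C@H](C)CCO[Si](C)(C)C(C)(C)C)C1CN(C)C | intermediate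
24 | trimethylammonium iodide of 23 | O=C1C[C@H]2[C@](C)(CCC[C@]2(C)C(=O)OCC[Si](C)(C)C)[C@H](CC[C@H](C)CCO[Si](C)(C)C(C)(C)C)C1C[N+](C)(C)C.[I-] | intermediate (not isolated)
25 | α-methylene ketone: C7 ketone, exocyclic C8=C17, H9 β, chain α; otherwise as 21 | O=C1C[C@H]2[C@](C)(CCC[C@]2(C)C(=O)OCC[Si](C)(C)C)[C@H](CC[C@H](C)CCO[Si](C)(C)C(C)(C)C)C1=C | intermediate
26 | allylic alcohol: 7-hydroxy (C7 unassigned), exocyclic C8=C17; otherwise as 25 | OC1C[C@H]2[C@](C)(CCC[C@]2(C)C(=O)OCC[Si](C)(C)C)[C@H](CC[C@H](C)CCO[Si](C)(C)C(C)(C)C)C1=C | intermediate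
27 | formate ester of 26 | O=COC1C[C@H]2[C@](C)(CCC[C@]2(C)C(=O)OCC[Si](C)(C)C)[C@H](CC[C@H](C)CCO[Si](C)(C)C(C)(C)C)C1=C | intermediate
28 | 2-(trimethylsilyl)ethyl (1S,4aR,5R,8aS)-5-[(3S)-5-{[tert-butyl(dimethyl)silyl]oxy}-3-methylpentyl]-1,4a-dimethyl-6-methylidenedecahydronaphthalene-1-carboxylate | C=C1CC[C@H]2[C@](C)(CCC[C@]2(C)C(=O)OCC[Si](C)(C)C)[C@@H]1CC[C@H](C)CCO[Si](C)(C)C(C)(C)C | intermediate
29 | 2-(trimethylsilyl)ethyl (1S,4aR,5R,8aS)-5-[(3S)-5-hydroxy-3-methylpentyl]-1,4a-dimethyl-6-methylidenedecahydronaphthalene-1-carboxylate | C=C1CC[C@H]2[C@](C)(CCC[C@]2(C)C(=O)OCC[Si](C)(C)C)[C@@H]1CC[C@H](C)CCO | intermediate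
30 | (E)-3-(3,4-dihydroxyphenyl)prop-2-enoic acid (caffeic acid) | O=C(O)/C=C/c1ccc(O)c(O)c1 | starting material
31 | tert-butyldimethylsilyl (E)-3-[3,4-bis({[tert-butyl(dimethyl)silyl]oxy})phenyl]prop-2-enoate | CC(C)(C)[Si](C)(C)OC(=O)/C=C/c1ccc(O[Si](C)(C)C(C)(C)C)c(O[Si](C)(C)C(C)(C)C)c1 | intermediate (not isolated)
32 | (E)-3-[3,4-bis({[tert-butyl(dimethyl)silyl]oxy})phenyl]prop-2-enoic acid | O=C(O)/C=C/c1ccc(O[Si](C)(C)C(C)(C)C)c(O[Si](C)(C)C(C)(C)C)c1 | intermediate
33 | 2-(trimethylsilyl)ethyl (1S,4aR,5R,8aS)-5-[(3S)-5-({(2E)-3-[3,4-bis({[tert-butyl(dimethyl)silyl]oxy})phenyl]prop-2-enoyl}oxy)-3-methylpentyl]-1,4a-dimethyl-6-methylidenedecahydronaphthalene-1-carboxylate | C=C1CC[C@H]2[C@](C)(CCC[C@]2(C)C(=O)OCC[Si](C)(C)C)[C@@H]1CC[C@H](C)CCOC(=O)/C=C/c1ccc(O[Si](C)(C)C(C)(C)C)c(O[Si](C)(C)C(C)(C)C)c1 | intermediate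
34 | (1S,4aR,5R,8aS)-5-[(3S)-5-{[(2E)-3-(3,4-dihydroxyphenyl)prop-2-enoyl]oxy}-3-methylpentyl]-1,4a-dimethyl-6-methylidenedecahydronaphthalene-1-carboxylic acid (CNP0130717.2) | C=C1CC[C@H]2[C@](C)(CCC[C@]2(C)C(=O)O)[C@@H]1CC[C@H](C)CCOC(=O)/C=C/c1ccc(O)c(O)c1 | target

## Step count and least certain steps

Total: 23 steps. Longest linear sequence: 18 steps (steps 1–9, 14–20, 22 and 23, from 1 to 34).

**Step 7 (new method).** The most likely failure is incomplete discrimination between the two enone arms, or between the two orientations of the enamine at C4. Slow enamine formation from the α-branched aldehyde would make this worse by letting uncatalysed closure compete. The fallback replaces catalysis by resolution and uses known chemistry. It sets out from 10: closure through the stoichiometric pyrrolidine enamine (Stork enamine Michael addition, AcOH buffer, aqueous hydrolysis) should give racemic material, that is 11 together with ent-11 F1. Pinnick oxidation as in step 8 then gives 12 together with ent-12 F2. Crystallisation of the 1-phenylethylammonium salt of 12 F3 and acidification bring the route back at 12; the amine is used as whichever enantiomer makes the salt of 12 the one that crystallises.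

**Step 15.** Hydride transfer to the fully substituted C9 next to quaternary C10 may be slow (stoichiometric [(Ph3P)CuH]6 is the first remedy). More seriously, the facial preference of the bicycle may be the reverse of that assumed, which would give the C9 epimer. In that case the same preference places a carbon nucleophile correctly, so the order of chain and hydrogen is exchanged. The fallback sets out from silyl enol ether 20, now formed with the chain α in the conjugate addition of step 14. Instead of being oxidised, 20 is treated directly with Me2N=CH2 I in CH2Cl2, and the route is rejoined at 23. No new compound is involved and one step is saved.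

**Step 19.** Hydride may be delivered to the primary terminus C17, giving the endocyclic C7=C8 alkene, or the allylpalladium intermediate may lose a β-hydrogen to give a diene. The fallback is an amine oxide route starting from 23:
- NaBH4 reduction to the amino alcohol F4;
- PhOC(S)Cl with DMAP to the phenyl thionocarbonate F5;
- Barton–McCombie deoxygenation (Bu3SnH, AIBN) to the tertiary amine F6;
- mCPBA to the amine N-oxide F7;
- Cope elimination on heating, which has only H8 available as β-hydrogen and so can form only the C8=C17 alkene, rejoining the route at 28.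

**Step 23.** Fragmentation of the hindered silylethyl ester may be slow enough for basic fluoride to cleave or transesterify the caffeate, or for the catecholate to oxidise. The fallback builds the cinnamate double bond last and needs no phenol protection. It sets out from 29: Bu4NF removes the silylethyl ester to give the hydroxy acid F8, warming with Meldrum's acid in toluene gives the malonic half ester F9, and Knoevenagel–Doebner condensation with 3,4-dihydroxybenzaldehyde (pyridine, catalytic piperidine) gives 34 directly.

## Further compounds

F1 | step 7 | ent-11, (1R,4aS,8aR)-1,4a-dimethyl-7-oxo-1,2,3,4,4a,7,8,8a-octahydronaphthalene-1-carbaldehyde | O=C1C[C@@H]2[C@@](C)(CCC[C@@]2(C)C=O)C=C1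
F2 | step 7 | ent-12, (1R,4aS,8aR)-1,4a-dimethyl-7-oxo-1,2,3,4,4a,7,8,8a-octahydronaphthalene-1-carboxylic acid | O=C1C[C@@H]2[C@@](C)(CCC[C@@]2(C)C(=O)O)C=C1
F3 | step 7 | 1-phenylethylammonium salt of 12 (one amine enantiomer, its stereocentre left unspecified in the SMILES) | O=C1C[C@H]2[C@](C)(CCC[C@]2(C)C(=O)[O-])C=C1.CC([NH3+])c1ccccc1
F0 | step 15 | none | none
F4 | step 19 | amino alcohol: 7-hydroxy-8-(dimethylaminomethyl) compound from 23 (C7, C8 unassigned) | OC1C[C@H]2[C@](C)(CCC[C@]2(C)C(=O)OCC[Si](C)(C)C)[C@H](CC[C@H](C)CCO[Si](C)(C)C(C)(C)C)C1CN(C)C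
F5 | step 19 | O-phenyl thionocarbonate of F4 | S=C(Oc3ccccc3)OC1C[C@H]2[C@](C)(CCC[C@]2(C)C(=O)OCC[Si](C)(C)C)[C@H](CC[C@H](C)CCO[Si](C)(C)C(C)(C)C)C1CN(C)C
F6 | step 19 | tertiary amine: 8-(dimethylaminomethyl) compound with C7 methylene (C8 unassigned) | CN(C)CC1CC[C@H]2[C@](C)(CCC[C@]2(C)C(=O)OCC[Si](C)(C)C)[C@@H]1CC[C@H](C)CCO[Si](C)(C)C(C)(C)C
F7 | step 19 | N-oxide of F6 | C[N+](C)([O-])CC1CC[C@H]2[C@](C)(CCC[C@]2(C)C(=O)OCC[Si](C)(C)C)[C@@H]1CC[C@H](C)CCO[Si](C)(C)C(C)(C)C
F8 | step 23 | (1S,4aR,5R,8aS)-5-[(3S)-5-hydroxy-3-methylpentyl]-1,4a-dimethyl-6-methylidenedecahydronaphthalene-1-carboxylic acid | C=C1CC[C@H]2[C@](C)(CCC[C@]2(C)C(=O)O)[C@@H]1CC[C@H](C)CCO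
F9 | step 23 | malonic half ester of F8 at O15 | C=C1CC[C@H]2[C@](C)(CCC[C@]2(C)C(=O)O)[C@@H]1CC[C@H](C)CCOC(=O)CC(=O)O
A1 | alternative 1 | cis-fused octalin methyl ester with C1=C2 alkene, C8 silyl ether and C15 pivalate | CC(C)(C)[Si](C)(C)O[C@@H]1CC[C@H]2[C@](C)(C=CC[C@]2(C)C(=O)OC)[C@@H]1CC[C@H](C)CCOC(=O)C(C)(C)C
A2 | alternative 2 | cis-fused C8 ketone with C10 methyl, C9 chain (4-methoxybenzyl ether) and C19 silyloxymethyl | O=C1CC[C@H]2[C@](C)(CCC[C@@H]2CO[Si](C)(C)C(C)(C)C)[C@@H]1CC[C@H](C)CCOCc1ccc(OC)cc1
A3 | alternative 2 | octalone (C8 ketone, C9=C10) with C19 silyloxymethyl | O=C1CC[C@H]2C(CCC[C@@H]2CO[Si](C)(C)C(C)(C)C)=C1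
A4 | alternative 2 | side-chain iodide, 4-methoxybenzyl ether | ICC[C@H](C)CCOCc1ccc(OC)cc1
A5 | alternative 3 | endo bicyclo[2.2.2]octene anhydride acetonide | C[C@@]12C(=O)OC(=O)[C@@H]1[C@]3(C)C=C[C@H]2[C@H]4OC(C)(C)O[C@@H]34
A6 | alternative 3 | acetonide of (1R,2S)-3-methylcyclohexa-3,5-diene-1,2-diol | CC1=CC=C[C@H]2OC(C)(C)O[C@@H]12
A7 | alternative 3 | citraconic anhydride | CC1=CC(=O)OC1=O
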